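**Plan**

- Retrosynthesis opens the five-membered ring of the indenone at C2=C3 and returns the C1 oxygen to C3 (retro alkyne–carbonyl metathesis), which gives a C2-symmetric bis(2-aroylaryl)acetylene that is an isomer of the target.
- The tolane is then cut at the two bonds on neighbouring carbons of ring A: C7a–C1 (aryl–alkyne) and C3a–C3 (aryl–acyl).
- Enabling feature: ring A bears its two carbon substituents on adjacent C3a and C7a, and C7a is flanked by the C7 methoxy group. This is the 1,2,3-pattern that an ortho-substituted aryl iodide gives on norbornene-relayed ortho C–H acylation with ipso alkynylation.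
- Forward: one iodoarene, made from 4-methoxy-3-methylphenol, is used twice, first with (triisopropylsilyl)acetylene to build the ring B arylacetylene, then with that alkyne to give the tolane.
- Methoxymethyl removal and acid-promoted ring closure then form the indenone, the only ring made in the route.
- The target has no stereocentre, so no stereochemistry has to be set.

Key step: step 8

Remark: atom numbers are those of 1H-inden-1-one (C1 carbonyl, C2, C3, C3a, C4–C7, C7a); ring A is the benzo ring of the indenone, ring B the aryl ring on C2; 2,6-dimethoxybenzoyl chloride is taken as a purchased starting material alongside the acid.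

**Route**

Step 1
Reactants: 1 4-methoxy-3-methylphenol
Product: 2 triisopropyl(4-methoxy-3-methylphenoxy)silane
Conditions: TIPSCl, imidazole, DMF, rt
Reagents that add atoms: triisopropylsilyl chloride, CC(C)[Si](Cl)(C(C)C)C(C)C
Why: Imidazole-mediated O-silylation of a phenol; the bulky silyl ether tolerates alkyllithiums and neither coordinates lithium nor leaves its own ortho positions accessible.

Step 2
Reactants: 2 triisopropyl(4-methoxy-3-methylphenoxy)silane
Product: 4 triisopropyl(3-iodo-4-methoxy-5-methylphenoxy)silane, via aryllithium 3 (not isolated)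
Conditions: s-BuLi, TMEDA, THF, −78 °C; then I2, THF, −78 °C to rt
Reagents that add atoms: iodine, II
Why: Directed ortho-metalation followed by iodinolysis: with the silyl ether shielding both of its neighbours, the methoxy group should steer lithiation to its only free ortho position, a site that electrophilic iodination (which would go ortho to the phenol oxygen) cannot reach.

Step 3
Reactants: 4 triisopropyl(3-iodo-4-methoxy-5-methylphenoxy)silane
Product: 5 3-iodo-4-methoxy-5-methylphenol
Conditions: Bu4NF (1 M in THF), THF, 0 °C
Reagents that add atoms: none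
Why: Fluoride-induced Si–O cleavage of an aryl silyl ether, to which the aryl iodide and the methyl ether are inert.

Step 4
Reactants: 5 3-iodo-4-methoxy-5-methylphenol
Product: 6 1-iodo-2-methoxy-5-(methoxymethoxy)-3-methylbenzene
Conditions: MOMCl, iPr2NEt, CH2Cl2, 0 °C to rt
Reagents that add atoms: chloromethyl methyl ether, COCCl
Why: O-Alkylation of the phenol to the methoxymethyl acetal, a small base-stable group that should crowd the neighbouring C–H far less than the silyl ether during palladation and acylation.

Step 5
Reactants: 7 2,6-dimethoxybenzoic acid; 8 2,6-dimethoxybenzoyl chloride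
Product: 9 2,6-dimethoxybenzoic anhydride
Conditions: Et3N, DMAP (cat.), CH2Cl2, 0 °C to rt
Reagents that add atoms: none
Why: DMAP-catalysed acylation of the carboxylate by the acid chloride (standard symmetrical anhydride synthesis); the electron-rich acyl chloride readily forms an acylpyridinium species despite its two ortho substituents.

Step 6
Reactants: 6 1-iodo-2-methoxy-5-(methoxymethoxy)-3-methylbenzene; 9 2,6-dimethoxybenzoic anhydride; 10 (triisopropylsilyl)acetylene
Product: 11 (2,6-dimethoxyphenyl)[3-methoxy-6-(methoxymethoxy)-4-methyl-2-[(triisopropylsilyl)ethynyl]phenyl]methanone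
Conditions: Pd(OAc)2 (10 mol %), P(2-furyl)3 (25 mol %), norbornene (2 equiv), Cs2CO3 (3 equiv), 9 (2.5 equiv), 10 (1.5 equiv), MeCN, 90 °C
Reagents that add atoms: none
Why: Catellani reaction (palladium/norbornene ortho C–H acylation by an anhydride with ipso alkynylation), the same manifold as step 8 but with a bulky silylacetylene that should neither insert into the palladacycle nor couple twice.

Step 7
Reactants: 11 (2,6-dimethoxyphenyl)[3-methoxy-6-(methoxymethoxy)-4-methyl-2-[(triisopropylsilyl)ethynyl]phenyl]methanone
Product: 12 (2,6-dimethoxyphenyl)[2-ethynyl-3-methoxy-6-(methoxymethoxy)-4-methylphenyl]methanone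
Conditions: Bu4NF (1 M in THF), THF, 0 °C
Reagents that add atoms: none
Why: Fluoride-mediated protodesilylation of a silylalkyne; the ketone is shielded by four ortho substituents and the methoxymethyl ether is stable to base.

Step 8
Reactants: 6 1-iodo-2-methoxy-5-(methoxymethoxy)-3-methylbenzene; 9 2,6-dimethoxybenzoic anhydride; 12 (2,6-dimethoxyphenyl)[2-ethynyl-3-methoxy-6-(methoxymethoxy)-4-methylphenyl]methanone
Product: 13 1,2-bis[2-(2,6-dimethoxybenzoyl)-6-methoxy-3-(methoxymethoxy)-5-methylphenyl]ethyne
Conditions: Pd(OAc)2 (10 mol %), P(2-furyl)3 (25 mol %), norbornene (2 equiv), Cs2CO3 (3 equiv), 6 (1.3 equiv), 9 (2.5 equiv), MeCN, 90 °C, 12 added over 4 h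
Reagents that add atoms: none
Why: Oxidative addition of 6 to zerovalent palladium, syn insertion of norbornene and palladation of the only free ortho C–H (the future C3a) should give the five-membered aryl–norbornyl palladacycle, which takes up anhydride 9 at its aryl carbon (oxidative addition to tetravalent palladium and reductive elimination, or the concerted equivalent) and so forms C3a–C3 with the 2,6-dimethoxybenzoyl group in place. With the methoxy group on one side and the new aroyl group on the other, norbornene is expelled by β-carbon elimination, and the arylpalladium carboxylate left at the future C7a is alkynylated by 12 under carbonate and reductively eliminates to form C7a–C1 of the tolane. The closest known reaction type is the Catellani ortho-acylation of aryl iodides with anhydrides terminated by a terminal alkyne; no ring is closed and no stereocentre is created. The step needs acylation to come before alkynylation and to occur only once: the single ortho C–H guarantees the latter, while copper-free conditions, excess norbornene and slow addition of 12 should hold back direct Sonogashira coupling until norbornene has left. The C7 methoxy group is the ortho substituent that directs the anhydride to the aryl rather than the norbornyl carbon and forces norbornene extrusion, and the small methoxymethyl ether next to C3a together with an excess of the hindered anhydride is chosen to ease the congested acyl transfer.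

Step 9
Reactants: 13 1,2-bis[2-(2,6-dimethoxybenzoyl)-6-methoxy-3-(methoxymethoxy)-5-methylphenyl]ethyne
Product: 14 1,2-bis[2-(2,6-dimethoxybenzoyl)-3-hydroxy-6-methoxy-5-methylphenyl]ethyne
Conditions: 3 M aq. HCl, MeOH/THF, 40 °C
Reagents that add atoms: none
Why: Acid-catalysed acetal exchange (methoxymethyl ether cleavage) in methanol, which captures the formaldehyde unit as its dimethyl acetal so that no electrophile remains to alkylate the electron-rich rings; aryl methyl ethers, ketones and the diarylalkyne should be untouched.

Step 10
Reactants: 14 1,2-bis[2-(2,6-dimethoxybenzoyl)-3-hydroxy-6-methoxy-5-methylphenyl]ethyne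
Product: 15 acredinone A, 2-[2-(2,6-dimethoxybenzoyl)-3-hydroxy-6-methoxy-5-methylphenyl]-3-(2,6-dimethoxyphenyl)-4-hydroxy-7-methoxy-6-methyl-1H-inden-1-one
Conditions: TfOH (5 equiv), CH2Cl2, 0 °C to rt
Reagents that add atoms: none
Why: Brønsted acid-promoted intramolecular alkyne–carbonyl metathesis of an ortho-alkynyl diaryl ketone, in which the protonated benzophenone carbon (C3) is attacked by the distal alkyne carbon (C2) to close the five-membered ring and the oxygen is passed to the proximal alkyne carbon (C1), giving the 2,3-diarylinden-1-one; because 14 is C2-symmetric either benzoyl group leads to the same product and the other remains as the ring B ketone.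

**Compound list**

1 | 4-methoxy-3-methylphenol | COc1ccc(O)cc1C | starting material
2 | triisopropyl(4-methoxy-3-methylphenoxy)silane | COc1ccc(O[Si](C(C)C)(C(C)C)C(C)C)cc1C | intermediate
3 | [2-methoxy-3-methyl-5-(triisopropylsilyloxy)phenyl]lithium (aryllithium) | COc1c([Li])cc(O[Si](C(C)C)(C(C)C)C(C)C)cc1C | intermediate
4 | triisopropyl(3-iodo-4-methoxy-5-methylphenoxy)silane | COc1c(I)cc(O[Si](C(C)C)(C(C)C)C(C)C)cc1C | intermediate
5 | 3-iodo-4-methoxy-5-methylphenol | COc1c(I)cc(O)cc1C | intermediate
6 | 1-iodo-2-methoxy-5-(methoxymethoxy)-3-methylbenzene | COCOc1cc(C)c(OC)c(I)c1 | intermediate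
7 | 2,6-dimethoxybenzoic acid | COc1cccc(OC)c1C(O)=O | starting material
8 | 2,6-dimethoxybenzoyl chloride | COc1cccc(OC)c1C(Cl)=O | starting material
9 | 2,6-dimethoxybenzoic anhydride | COc1cccc(OC)c1C(=O)OC(=O)c1c(OC)cccc1OC | intermediate
10 | (triisopropylsilyl)acetylene | C#C[Si](C(C)C)(C(C)C)C(C)C | starting material
11 | (2,6-dimethoxyphenyl)[3-methoxy-6-(methoxymethoxy)-4-methyl-2-[(triisopropylsilyl)ethynyl]phenyl]methanone | COCOc1cc(C)c(OC)c(C#C[Si](C(C)C)(C(C)C)C(C)C)c1C(=O)c1c(OC)cccc1OC | intermediate
12 | (2,6-dimethoxyphenyl)[2-ethynyl-3-methoxy-6-(methoxymethoxy)-4-methylphenyl]methanone | C#Cc1c(OC)c(C)cc(OCOC)c1C(=O)c1c(OC)cccc1OC | intermediate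
13 | 1,2-bis[2-(2,6-dimethoxybenzoyl)-6-methoxy-3-(methoxymethoxy)-5-methylphenyl]ethyne | COc1cccc(OC)c1C(=O)c1c(OCOC)cc(C)c(OC)c1C#Cc1c(OC)c(C)cc(OCOC)c1C(=O)c1c(OC)cccc1OC | intermediate
14 | 1,2-bis[2-(2,6-dimethoxybenzoyl)-3-hydroxy-6-methoxy-5-methylphenyl]ethyne | COc1cccc(OC)c1C(=O)c1c(O)cc(C)c(OC)c1C#Cc1c(OC)c(C)cc(O)c1C(=O)c1c(OC)cccc1OC | intermediate
15 | acredinone A | COc1cccc(OC)c1C(=O)c1c(O)cc(C)c(OC)c1C1=C(c2c(OC)cccc2OC)c2c(O)cc(C)c(OC)c2C1=O | target

**Step count**

Total steps: 10. Longest linear sequence: 9 (steps 1–4 and 6–10; step 5 is a one-step branch).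

**Steps most likely to fail**

1. Step 8. Acyl transfer from the doubly ortho-substituted anhydride to the palladacycle may be too slow next to the methoxymethoxy group, so the palladium intermediates could be drained by direct alkynylation at C7a, by norbornene-retaining pathways or by protodeiodination. The fallback sets out from 6 and returns at 13. Deprotonation of 6 with LiN(iPr)2 (THF, −78 °C) at the C–H between iodine and the methoxymethoxy group and trapping with 2,6-dimethoxybenzaldehyde should give the racemic carbinol (2,6-dimethoxyphenyl)[2-iodo-3-methoxy-6-(methoxymethoxy)-4-methylphenyl]methanol F1. Dess–Martin oxidation should then give (2,6-dimethoxyphenyl)[2-iodo-3-methoxy-6-(methoxymethoxy)-4-methylphenyl]methanone F2. A conventional Sonogashira coupling of F2 with 12 (PdCl2(PPh3)2, CuI, Et3N, DMF, 60 °C) should deliver 13.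

2. Step 6. The same sluggish acyl transfer could let the silylacetylene couple directly with the aryl iodide before the ortho position is acylated. The fallback sets out from 6 and returns at 11. Lithiation of 6 with LiN(iPr)2 (THF, −78 °C) and formylation with DMF should give 2-iodo-3-methoxy-6-(methoxymethoxy)-4-methylbenzaldehyde F3. Sonogashira coupling with 10 (PdCl2(PPh3)2, CuI, Et3N, THF) should give 3-methoxy-6-(methoxymethoxy)-4-methyl-2-[(triisopropylsilyl)ethynyl]benzaldehyde F4. Addition of 2,6-dimethoxyphenyllithium (from 1,3-dimethoxybenzene and n-BuLi) at −78 °C should give the racemic carbinol (2,6-dimethoxyphenyl)[3-methoxy-6-(methoxymethoxy)-4-methyl-2-[(triisopropylsilyl)ethynyl]phenyl]methanol F5, and Dess–Martin oxidation should give 11.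

3. Step 10. Under strong acid the carbonyl oxygen rather than the carbonyl carbon may engage the alkyne, leading to oxygen-heterocyclic cations that do not go on to the indenone under anhydrous conditions, or the free phenols may displace a neighbouring methoxy group with ring closure. The fallback sets out from 13 and returns at 15. Hydration of the alkyne with (Ph3P)AuNTf2 (5 mol %) and water in 1,4-dioxane at 60 °C, assisted by the ortho benzoyl oxygen, should give 1,2-bis[2-(2,6-dimethoxybenzoyl)-6-methoxy-3-(methoxymethoxy)-5-methylphenyl]ethan-1-one F6; either sense of water addition gives the same ketone because 13 is symmetric. Intramolecular aldol condensation of the benzylic methylene onto the neighbouring diaryl ketone (KOH, MeOH/THF, 50 °C) should give 2-[2-(2,6-dimethoxybenzoyl)-6-methoxy-3-(methoxymethoxy)-5-methylphenyl]-3-(2,6-dimethoxyphenyl)-7-methoxy-4-(methoxymethoxy)-6-methyl-1H-inden-1-one F7. Methanolic HCl should then remove both methoxymethyl groups to give 15.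

Further compounds
F1 | step 8 | (2,6-dimethoxyphenyl)[2-iodo-3-methoxy-6-(methoxymethoxy)-4-methylphenyl]methanol (racemic) | COCOc1cc(C)c(OC)c(I)c1C(O)c1c(OC)cccc1OC
F2 | step 8 | (2,6-dimethoxyphenyl)[2-iodo-3-methoxy-6-(methoxymethoxy)-4-methylphenyl]methanone | COCOc1cc(C)c(OC)c(I)c1C(=O)c1c(OC)cccc1OC
F3 | step 6 | 2-iodo-3-methoxy-6-(methoxymethoxy)-4-methylbenzaldehyde | COCOc1cc(C)c(OC)c(I)c1C=O
F4 | step 6 | 3-methoxy-6-(methoxymethoxy)-4-methyl-2-[(triisopropylsilyl)ethynyl]benzaldehyde | COCOc1cc(C)c(OC)c(C#C[Si](C(C)C)(C(C)C)C(C)C)c1C=O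
F5 | step 6 | (2,6-dimethoxyphenyl)[3-methoxy-6-(methoxymethoxy)-4-methyl-2-[(triisopropylsilyl)ethynyl]phenyl]methanol (racemic) | COCOc1cc(C)c(OC)c(C#C[Si](C(C)C)(C(C)C)C(C)C)c1C(O)c1c(OC)cccc1OC
F6 | step 10 | 1,2-bis[2-(2,6-dimethoxybenzoyl)-6-methoxy-3-(methoxymethoxy)-5-methylphenyl]ethan-1-one | COc1cccc(OC)c1C(=O)c1c(OCOC)cc(C)c(OC)c1C(=O)Cc1c(OC)c(C)cc(OCOC)c1C(=O)c1c(OC)cccc1OC
F7 | step 10 | 2-[2-(2,6-dimethoxybenzoyl)-6-methoxy-3-(methoxymethoxy)-5-methylphenyl]-3-(2,6-dimethoxyphenyl)-7-methoxy-4-(methoxymethoxy)-6-methyl-1H-inden-1-one | COc1cccc(OC)c1C(=O)c1c(OCOC)cc(C)c(OC)c1C1=C(c2c(OC)cccc2OC)c2c(OCOC)cc(C)c(OC)c2C1=O
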